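- Percent of the substrate charged is the unit in which the autumn and dawn flasks look alike: substrate differs (20 mM against 13 mM), c(coupling partner) starts at 26 mM in both, and substrate is the limiting reagent.

| flask | substrate | coupling partner | remark | time |
|---|---|---|---|---|
| autumn | 20 mM | 26 mM | the very flask that is asked about, followed so far |  |
| dawn | 13 mM | 26 mM | run made earlier |  |
| flask | 20 mM | 26.0 mM |  | 12 h |

| run | time / h | target / % | isomer of the product A / % |
|---|---|---|---|
| autumn | 0.250 | 3.9 | 0.1 |
| autumn | 0.667 | 10.0 | 0.8 |
| autumn | 1.33 | 17.6 | 1.0 |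
| autumn | 2.00 | 23.1 | 1.5 |
| autumn | 3.00 | 30.4 | 2.4 |
| autumn | 4.00 | 36.3 | 3.1 |
| autumn | 5.00 | 40.2 | 3.1 |
| dawn | 0.250 | 3.8 | 0.3 |
| dawn | 0.667 | 10.4 | 0.4 |
| dawn | 1.33 | 18.0 | 1.3 |
| dawn | 2.00 | 24.1 | 1.5 |
| dawn | 3.00 | 32.9 | 2.3 |
| dawn | 4.00 | 37.9 | 3.1 |
| dawn | 5.00 | 42.9 | 3.5 |

(each reading ± 0.3 percentage points)



1. concentration of target at 12 h, in mM
2. concentration of isomer of the product A at 12 h, in mM
3. concentration of isomer of the product B at 12 h, in mM

- At 5.00 h the target reads 42.9% in dawn against 40.2% in autumn, because at 4.00 h, counting the two read products, dawn keeps more c(coupling partner), 20.7 mM against 18.1 mM.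
- The autumn reading at 0.667 h, corrected for mean depletion, gives a making constant of 6.31 M⁻¹ h⁻¹.
- At 4.00 h that constant predicts 1.39 mM h⁻¹ of target, but between 3.00 h and 5.00 h the autumn flask gains 0.980 mM h⁻¹.
- Taking this gap as target going over to isomer of the product B, first order in target, and dividing it by c(target) gives the loss constant kL = 0.0560 h⁻¹, a rough reading from a difference of two rates; control changes hands where the making constant times c(substrate) times c(coupling partner) equals kL times c(target).
- My test for 12 h: assume target at 10.0 mM, half the charge, and a run average of 0.7 of that level, so that 4.70 mM has been lost by then.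
- With the share of isomer of the product A read in autumn, making over loss is then 0.477, so my estimate puts target under 10.0 mM.
- The same reckoning puts isomer of the product A near 1.13 mM.
- It puts isomer of the product B near 4.70 mM, the amount taken as lost.
- The forecast gives 10.9 mM of target, 1.1 mM of isomer of the product A and 0.2 mM of isomer of the product B, noting “Isomer B has never been observed”.
- At 12 h the flask holds 9.69 mM of target, 0.934 mM of isomer of the product A and 3.37 mM of isomer of the product B.

    substrate + coupling partner ⇌ target (K = 540 M⁻¹, k = 6.30 M⁻¹ h⁻¹)
    substrate + coupling partner ⇌ isomer of the product A (K = 110 M⁻¹, k = 0.430 M⁻¹ h⁻¹)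
    target ⇌ isomer of the product B (K = 14.0, k = 0.0380 h⁻¹)

- In this flask target is made 6.42 times as fast as it is used up at 2.95 h, each step taken net, and that ratio is 0.949 at 12.0 h, so the crossing lies between these two times. With kL and the amounts standing at 12 h, making over loss in the same flask comes to 0.837.
- For the flask left until 20 h, kL·c(target) kept up for the extra hours adds 4.34 mM to isomer of the product B, giving 7.71 mM, with target falling. That flask holds 6.11 mM of isomer of the product B and 8.78 mM of target.

The data were generated by integration on assumed constants, noise included.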